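Start from a leftover, the number to carry through this text: W = 0.480 mM, the working catalyst. It is the free catalyst charged minus the impurity charged, on my assumption that each impurity kills one catalyst for good.

all flasks: starting material 0.29 M; gas phase 11 mM (held); free catalyst 0.84 mM; impurity 0.36 mM

| run | added ligand | remark | time |
|---|---|---|---|
| Sunday's | 0.91 mM | the very flask that is asked about, followed so far |  |
| Monday's | 0.46 mM | run made earlier |  |
| flask | 0.91 mM |  | 8.0 h |

| run | time / h | product / % | starting material / % |
|---|---|---|---|
| Sunday's | 0.133 | 2.3 | 99.5 |
| Sunday's | 0.333 | 3.4 | 95.6 |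
| Sunday's | 0.667 | 8.6 | 91.8 |
| Sunday's | 1.00 | 12.7 | 87.5 |
| Sunday's | 1.33 | 16.1 | 85.0 |
| Sunday's | 2.00 | 22.1 | 76.4 |
| Sunday's | 2.50 | 27.6 | 73.5 |
| Monday's | 0.333 | 5.0 | 94.8 |
| Monday's | 0.833 | 14.1 | 86.3 |
| Monday's | 1.50 | 23.4 | 76.9 |
| Monday's | 2.50 | 36.9 | 63.4 |
| Monday's | 3.00 | 42.3 | 57.0 |
| Monday's | 4.00 | 53.8 | 46.3 |
| Monday's | 6.00 | 69.9 | 30.8 |

(each reading ± 0.5 percentage points)

- at the start none of the gas phase is in solution

- spring: doubling the transfer coefficient of the gas phase, all else as stated
- winter: doubling the amount of free catalyst, all else as stated
- dusk: doubling the saturation concentration of gas phase, all else as stated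

- the product standing at 8.0 h, as a percentage of the starting material charged
- the change that raises the amount of product at 8.0 h, in percent of the starting material charged most ("none" if none brings more than 2 percentage points) (spring / winter / dusk / none)
- amount of product at 8.0 h, in percent of the starting material charged, after dusk

Now run the flask, which is Sunday's run continued, in slow motion. In the first instants no gas is in solution, and the impurity is the limiting reagent of the poisoning, at 0.36 mM against 0.84 mM of free catalyst. Sunday's first reading already shows 2.3% product at 0.133 h, a time much shorter than the 8.0 h asked, so I see no lag worth counting.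

In the middle, a saturated solution holds dissolved gas equal to 3.79% of the starting material charged, so, if each product takes up one gas, the gas must be refilled continually. Sunday's last reading gives a pseudo-first-order constant k = 0.129 h⁻¹. Monday, with half the ligand and the same W, reads 0.184 h⁻¹ at that time, which is faster, so the ligand seems to hold part of W back. Monday's constant reaches 0.200 h⁻¹ by 6.00 h, so my estimate may run low.

At the end, the product should climb toward the whole charge, and my reckoning at 8.0 h gives 64.4%. With ligand fixed, I scale k with W. Winter makes W 1.32 mM, hence 94.1%. Dusk, if the rate is first order in gas, gives 87.3%, which is less. Spring I rate low.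

The forecast said 67%, winter and 90% after dusk, reading “partial gas-transfer limitation”.

The flask gives 65.5%; winter gains 33 percentage points, and dusk reaches 89.4%.

    gas phase ⇌ dissolved gas, rate k1*(csat - [dissolved gas]) (kL = 0.240 min⁻¹)
    starting material + dissolved gas + free catalyst → free catalyst + product (k = 1400 M⁻² min⁻¹)
    free catalyst + added ligand ⇌ idle complex (K = 3100 M⁻¹, k = 390 M⁻¹ min⁻¹)
    free catalyst + impurity → spent catalyst (k = 310 M⁻¹ min⁻¹)

In the flask at 8.00 h, spent catalyst stands at 42.9% of the catalyst charged, while free catalyst at 20.0% and idle complex at 37.1% together match W, which is 57.1% of the charge. Now take the neighbour, the same flask charged with 5.0 × 10⁻⁴ M of free catalyst: W falls to 0.140 mM, and scaling k gives 26.0%. That neighbour gave 27.6%.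

Readings and results come from a simulation for substances that don't exist; the scatter is artificial.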